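**Assumption:** the SMILES is read, in daucane numbering, as 1R,4R,5S,6S,8R,9S. Numbering used below: C1 = ring‑fusion C(CH3); C2, C3 = CH2; C4 = C(OH)(i‑Pr); C5 = ring‑fusion CH; C6 = CH–O; C7 = CH2; C8 = C(CH3); C9 = CH; C10 = CH2.

## Retrosynthetic overview

1. Target ⇐ phenol‑protected 6‑O‑aroyl epoxide ⇐ diol 15, by epoxidation of C8=C9 directed by the 6‑OH, then acylation.
2. Diol 15 ⇐ ring‑closing metathesis at C8=C9 (seven‑membered ring formed last) ⇐ cyclopentanone + i‑Pr nucleophile (sets C4).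
3. Cyclopentanone (five‑membered ring formed first) ⇐ Rh‑catalysed 4‑pentenal hydroacylation (C3–C4 bond).
4. Acyclic aldehyde ⇐ chelate‑controlled dianionic Ireland–Claisen (C1–C5 bond; sets quaternary C1 and C5 from the C6 carbinol and the E‑alkene geometry).
5. Claisen ester ⇐ ethyl (R)‑4‑chloro‑3‑hydroxybutanoate (source of C6) + isopropenyl Grignard, and (E)‑3‑methylhexa‑2,5‑dien‑1‑ol from pent‑1‑en‑4‑yne.

## Route

**Step 1**
Reactants: 1, ethyl (3R)‑4‑chloro‑3‑hydroxybutanoate
Product: 3, ethyl (3S)‑3‑hydroxy‑5‑methylhex‑5‑enoate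
Conditions: isopropenylMgBr (3.2 equiv), CuI (10 mol %), THF, −40 → 0 °C
Reagents that add atoms: 2, isopropenylmagnesium bromide, CC(=C)[Mg]Br
Why: The chlorohydrin alkoxide closes to the epoxy ester in situ and a Cu‑catalysed Grignard epoxide opening occurs at the terminal CH2, so the carbinol centre is untouched (R→S is only a CIP priority change).

**Step 2**
Reactants: 4, pent‑1‑en‑4‑yne
Product: 7, (2E)‑3‑methylhexa‑2,5‑dien‑1‑ol
Conditions: Me3Al, Cp2ZrCl2 (20 mol %), CH2Cl2, 0 °C → rt; then n‑BuLi, (CH2O)n, THF, −78 °C → rt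
Reagents that add atoms: 5, trimethylaluminium, C[Al](C)C; 6, paraformaldehyde (formaldehyde), C=O
Why: Negishi Zr‑catalysed syn‑methylalumination of the terminal alkyne, then trapping of the alkenylalanate with formaldehyde with retention, gives only the E trisubstituted allylic alcohol; the terminal alkene is inert.

**Step 3**
Reactants: 3, ethyl (3S)‑3‑hydroxy‑5‑methylhex‑5‑enoate; 7, (2E)‑3‑methylhexa‑2,5‑dien‑1‑ol
Product: 8, (2E)‑3‑methylhexa‑2,5‑dien‑1‑yl (3S)‑3‑hydroxy‑5‑methylhex‑5‑enoate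
Conditions: Otera distannoxane catalyst (5 mol %), 7 (1.3 equiv), toluene, reflux (−EtOH)
Reagents that add atoms: none
Why: Neutral distannoxane‑catalysed transesterification driven by ethanol removal; the primary allylic alcohol out‑competes the secondary OH and no stereocentre is involved.

**Step 4**
Reactants: 8
Product: 9, (2S,3S)‑3‑hydroxy‑5‑methyl‑2‑[(3S)‑3‑methylhexa‑1,5‑dien‑3‑yl]hex‑5‑enoic acid
Conditions: LDA (2.3 equiv), THF, −78 °C → rt, then 50 °C; H3O+
Reagents that add atoms: none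
Why: Dianionic Ireland–Claisen [3,3] rearrangement. The Li‑chelated enolate (enolate O cis to C6) reacts through a chair transition state on the face anti to the methallyl group, which sets C5 anti to the OH (Fráter–Seebach sense). The E‑alkene puts CH3 pseudo‑axial and the allyl arm pseudo‑equatorial, which fixes quaternary C1 with the C6 chain syn to CH3.

**Step 5**
Reactants: 9
Product: 10, (2R,3S)‑5‑methyl‑2‑[(3S)‑3‑methylhexa‑1,5‑dien‑3‑yl]hex‑5‑ene‑1,3‑diol
Conditions: LiAlH4, THF, 0 °C → reflux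
Reagents that add atoms: none
Why: Hydride reduction of the carboxylate to the primary alcohol; isolated alkenes and stereocentres are untouched (descriptor change at C5 is CIP only).

**Step 6**
Reactants: 10
Product: 11, (2S,3S)‑3‑hydroxy‑5‑methyl‑2‑[(3S)‑3‑methylhexa‑1,5‑dien‑3‑yl]hex‑5‑enal
Conditions: TEMPO (10 mol %), PhI(OAc)2, CH2Cl2, rt
Reagents that add atoms: none
Why: TEMPO/oxoammonium oxidation is selective for the primary over the secondary alcohol and stops at the aldehyde; neutral conditions avoid α‑epimerisation and retro‑aldol.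

**Step 7**
Reactants: 11
Product: 12, (2S,3R)‑2‑[(1S)‑1‑hydroxy‑3‑methylbut‑3‑en‑1‑yl]‑3‑methyl‑3‑(prop‑2‑en‑1‑yl)cyclopentan‑1‑one
Conditions: [Rh(dppe)]BF4 (5 mol %, from [Rh(nbd)(dppe)]BF4/H2), acetone, rt
Reagents that add atoms: none
Why: Rh(I)‑catalysed intramolecular hydroacylation of a 4‑pentenal; only the vinyl group can form the six‑membered acyl‑rhodacycle, so C3–C4 closes to the cyclopentanone and no stereocentre is touched.

**Step 8**
Reactants: 12
Product: 14, (1R,2S,3R)‑2‑[(1S)‑1‑hydroxy‑3‑methylbut‑3‑en‑1‑yl]‑3‑methyl‑1‑(propan‑2‑yl)‑3‑(prop‑2‑en‑1‑yl)cyclopentan‑1‑ol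
Conditions: i‑PrMgCl (3.5 equiv), anhydrous CeCl3, THF, −78 °C
Reagents that add atoms: 13, isopropylmagnesium chloride, CC(C)[Mg]Cl
Why: Organocerium (Imamoto) 1,2‑addition suppresses enolisation and reduction; i‑Pr attacks the ketone face opposite the adjacent C5 side chain, giving the tertiary OH cis to that chain (C4 R).

**Step 9**
Reactants: 14
Product: 15, (3R,3aS,4S,8aR)‑6,8a‑dimethyl‑3‑(propan‑2‑yl)‑1,2,3,3a,4,5,8,8a‑octahydroazulene‑3,4‑diol
Conditions: Grubbs II (5 mol %), CH2Cl2 (5 mM), 40 °C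
Reagents that add atoms: none
Why: Ring‑closing metathesis of the allyl and methallyl groups gives the trisubstituted cycloheptene C8=C9 with loss of ethylene; the trans ring fusion is already fixed by C1/C5.

**Step 10**
Reactants: 15
Product: 17, 8α,9α‑epoxy diol (1R,4R,5S,6S,8R,9S)
Conditions: VO(acac)2 (5 mol %), t‑BuOOH, CH2Cl2, 0 °C → rt
Reagents that add atoms: 16, tert‑butyl hydroperoxide, CC(C)(C)OO
Why: Vanadium‑catalysed hydroxyl‑directed epoxidation; the homoallylic 6α‑OH delivers oxygen to the alkene face syn to itself, giving the cis‑epoxy alcohol (8R,9S).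

**Step 11**
Reactants: 17
Product: 19, 6‑O‑{4‑[(tert‑butyldimethylsilyl)oxy]benzoyl} derivative of the 8α,9α‑epoxy diol
Conditions: 18, EDC·HCl, DMAP, CH2Cl2, rt
Reagents that add atoms: 18, 4‑[(tert‑butyldimethylsilyl)oxy]benzoic acid, OC(=O)c1ccc(O[Si](C)(C)C(C)(C)C)cc1
Why: Steglich esterification acylates the secondary 6‑OH with retention; the tertiary 4‑OH is unreactive and the neutral conditions preserve the epoxide.

**Step 12**
Reactants: 19
Product: 20, target
Conditions: TBAF, AcOH (1:1), THF, 0 °C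
Reagents that add atoms: none
Why: Fluoride cleaves the aryl silyl ether; buffering leaves the benzoate and epoxide intact.

## Compound list

1 | ethyl (3R)‑4‑chloro‑3‑hydroxybutanoate | CCOC(=O)C[C@@H](O)CCl | starting material
2 | isopropenylmagnesium bromide | CC(=C)[Mg]Br | starting material (reagent)
3 | ethyl (3S)‑3‑hydroxy‑5‑methylhex‑5‑enoate | CCOC(=O)C[C@@H](O)CC(C)=C | intermediate
4 | pent‑1‑en‑4‑yne | C=CCC#C | starting material
5 | trimethylaluminium | C[Al](C)C | starting material (reagent)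
6 | paraformaldehyde (formaldehyde) | C=O | starting material (reagent)
7 | (2E)‑3‑methylhexa‑2,5‑dien‑1‑ol | OC/C=C(\C)CC=C | intermediate
8 | (2E)‑3‑methylhexa‑2,5‑dien‑1‑yl (3S)‑3‑hydroxy‑5‑methylhex‑5‑enoate | C=C(C)C[C@H](O)CC(=O)OC/C=C(\C)CC=C | intermediate
9 | (2S,3S)‑3‑hydroxy‑5‑methyl‑2‑[(3S)‑3‑methylhexa‑1,5‑dien‑3‑yl]hex‑5‑enoic acid | C=C[C@](C)(CC=C)[C@H](C(=O)O)[C@@H](O)CC(C)=C | intermediate
10 | (2R,3S)‑5‑methyl‑2‑[(3S)‑3‑methylhexa‑1,5‑dien‑3‑yl]hex‑5‑ene‑1,3‑diol | C=C[C@](C)(CC=C)[C@H](CO)[C@@H](O)CC(C)=C | intermediate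
11 | (2S,3S)‑3‑hydroxy‑5‑methyl‑2‑[(3S)‑3‑methylhexa‑1,5‑dien‑3‑yl]hex‑5‑enal | C=C[C@](C)(CC=C)[C@H](C=O)[C@@H](O)CC(C)=C | intermediate
12 | (2S,3R)‑2‑[(1S)‑1‑hydroxy‑3‑methylbut‑3‑en‑1‑yl]‑3‑methyl‑3‑allylcyclopentan‑1‑one | O=C1CC[C@](C)(CC=C)[C@H]1[C@@H](O)CC(C)=C | intermediate
13 | isopropylmagnesium chloride | CC(C)[Mg]Cl | starting material (reagent)
14 | (1R,2S,3R)‑2‑[(1S)‑1‑hydroxy‑3‑methylbut‑3‑en‑1‑yl]‑3‑methyl‑1‑isopropyl‑3‑allylcyclopentan‑1‑ol | CC(C)[C@]1(O)CC[C@](C)(CC=C)[C@H]1[C@@H](O)CC(C)=C | intermediate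
15 | (3R,3aS,4S,8aR)‑6,8a‑dimethyl‑3‑(propan‑2‑yl)‑1,2,3,3a,4,5,8,8a‑octahydroazulene‑3,4‑diol | CC(C)[C@]1(O)CC[C@]2(C)CC=C(C)C[C@H](O)[C@H]21 | intermediate
16 | tert‑butyl hydroperoxide | CC(C)(C)OO | starting material (reagent)
17 | 8α,9α‑epoxy diol | CC(C)[C@]1(O)CC[C@]2(C)C[C@@H]3O[C@]3(C)C[C@H](O)[C@H]21 | intermediate
18 | 4‑[(tert‑butyldimethylsilyl)oxy]benzoic acid | OC(=O)c1ccc(O[Si](C)(C)C(C)(C)C)cc1 | starting material
19 | 6‑O‑[4‑(TBSO)benzoyl] derivative of the 8α,9α‑epoxy diol | CC(C)[C@]1(O)CC[C@]2(C)C[C@@H]3O[C@]3(C)C[C@H](OC(=O)c3ccc(O[Si](C)(C)C(C)(C)C)cc3)[C@H]21 | intermediate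
20 | target | CC(C)[C@]1(O)CC[C@]2(C)C[C@@H]3O[C@]3(C)C[C@H](OC(=O)c3ccc(O)cc3)[C@H]21 | target

## Summary

Total steps: 12. Longest linear sequence: 11 (steps 1, 3–12; step 2 is the convergent branch).

Steps most likely to fail, with fallbacks:

1. **Step 4, dianionic Ireland–Claisen** (congested quaternary centre; diastereocontrol rests on the chelate and chair models). Fallback: set C1 by catalysis instead. Make enantioenriched 4‑allyl‑4‑methylcyclopent‑2‑enone by Pd‑catalysed decarboxylative allylic alkylation of the cyclopentenone vinylogous ester followed by reduction/hydrolysis, then α′‑aldol with 3‑methylbut‑3‑enal and conjugate reduction to 12, accepting separation of C5/C6 diastereomers.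
2. **Step 7, Rh hydroacylation** (free β‑hydroxy aldehyde, three alkenes; decarbonylation or isomerisation possible). Fallback: close the ring at C2=C3 instead. Add vinylMgBr to 11, run RCM of the resulting 1,6‑diene to the cyclopentenol, oxidise to the enone and do a Stryker conjugate reduction to reach 12.
3. **Step 8, i‑Pr addition** to a hindered, enolisable β‑hydroxy ketone (reduction, retro‑aldol or C5 epimerisation possible). Fallback: change the order and the nucleophile. Run RCM on 12 first, add isopropenyl‑cerium to the rigid trans‑fused bicyclic ketone, then hydrogenate the 1,1‑disubstituted alkene selectively with Wilkinson's catalyst to reach 15.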